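## Retrosynthetic overview

1. Target ⇐ its phenol benzyl ether; hydrogenolysis is the last step.
2. Oxolane ring ⇐ C2–O1 bond: acid-mediated closure of a benzylic carbinol onto a primary hydroxyl of an acyclic triol (second and last ring formed).
3. Triol ⇐ LiAlH4 opening of a trans-3,4-disubstituted γ-butyrolactone, whose C3–CH(OH)Ar bond ⇐ intermolecular aldol of the lactone lithium enolate with 3,4,5-trimethoxybenzaldehyde (key C–C bond).
4. (S)-4-(Arylmethyl)-γ-butyrolactone (first ring formed, later opened) ⇐ Evans alkylation of an N-succinyl oxazolidinone with a benzylic bromide, reductive auxiliary removal, lactonisation.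
5. Benzylic bromide ⇐ 3-hydroxy-4,5-dimethoxybenzaldehyde (benzylation, reduction, bromination).

Assumption: the carbinol carbon of 15 and 16 is carried as a mixture of both epimers and left unassigned, because step 10 erases and resets it.

## Route

**Step 1**
Reactants: 1 3-hydroxy-4,5-dimethoxybenzaldehyde
Product: 2 3-(benzyloxy)-4,5-dimethoxybenzaldehyde
Conditions: BnBr (1.2 equiv), K2CO3 (2 equiv), DMF, rt
Reagents that add atoms: benzyl bromide, BrCc1ccccc1
Why: Williamson ether synthesis on the phenoxide; the aldehyde is inert to carbonate and the benzyl ether survives every later step until the final hydrogenolysis.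

**Step 2**
Reactants: 2 3-(benzyloxy)-4,5-dimethoxybenzaldehyde
Product: 3 [3-(benzyloxy)-4,5-dimethoxyphenyl]methanol
Conditions: NaBH4, MeOH, 0 °C → rt
Reagents that add atoms: none
Why: Borohydride reduction of an aryl aldehyde to the benzylic alcohol, with no other reducible group present.

**Step 3**
Reactants: 3 [3-(benzyloxy)-4,5-dimethoxyphenyl]methanol
Product: 4 1-(benzyloxy)-5-(bromomethyl)-2,3-dimethoxybenzene
Conditions: PBr3 (0.4 equiv), CH2Cl2, 0 °C; used without storage
Reagents that add atoms: phosphorus tribromide, BrP(Br)Br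
Why: Bromination of an activated benzylic alcohol through its phosphite ester (SN2), under conditions that leave aryl ethers alone.

**Step 4**
Reactants: 5 (4S)-4-benzyl-1,3-oxazolidin-2-one; 6 4-tert-butoxy-4-oxobutanoic acid (mono-tert-butyl succinate)
Product: 8 tert-butyl 4-[(4S)-4-benzyl-2-oxo-1,3-oxazolidin-3-yl]-4-oxobutanoate, via mixed pivalic anhydride 7 (not isolated)
Conditions: 6, PivCl, Et3N, THF, −20 °C; then LiCl, 5, −20 °C → rt
Reagents that add atoms: pivaloyl chloride, CC(C)(C)C(Cl)=O (its atoms are carried only by 7 and leave again as pivalate)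
Why: Mixed-anhydride N-acylation of the oxazolidinone (LiCl/Et3N activation), in which the hindered pivaloyl carbonyl is not attacked and the tert-butyl ester is untouched.

**Step 5**
Reactants: 8 tert-butyl 4-[(4S)-4-benzyl-2-oxo-1,3-oxazolidin-3-yl]-4-oxobutanoate; 4 1-(benzyloxy)-5-(bromomethyl)-2,3-dimethoxybenzene
Product: 10 tert-butyl (3S)-3-[3-(benzyloxy)-4,5-dimethoxybenzyl]-4-[(4S)-4-benzyl-2-oxo-1,3-oxazolidin-3-yl]-4-oxobutanoate, via sodium enolate 9 (not isolated)
Conditions: NaHMDS (1.1 equiv), THF, −78 °C; then 4 (1.2 equiv), −78 → −30 °C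
Reagents that add atoms: sodium bis(trimethylsilyl)amide, C[Si](C)(C)[N-][Si](C)(C)C.[Na+] (only its sodium, and only in 9)
Why: Evans asymmetric alkylation, in which the imide α-CH2 (more acidic than the ester α-CH2) gives the chelated (Z)-sodium enolate and the bromide enters on the face opposite the auxiliary's benzyl group, setting the new centre as (3S) (typically ≥95:5).

**Step 6**
Reactants: 10 tert-butyl (3S)-3-[3-(benzyloxy)-4,5-dimethoxybenzyl]-4-[(4S)-4-benzyl-2-oxo-1,3-oxazolidin-3-yl]-4-oxobutanoate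
Product: 11 tert-butyl (3S)-3-[3-(benzyloxy)-4,5-dimethoxybenzyl]-4-hydroxybutanoate
Conditions: LiBH4 (1.5 equiv), H2O (1.5 equiv), Et2O/THF, 0 °C
Reagents that add atoms: none
Why: Reductive cleavage of the N-acyl oxazolidinone, where the lithium-chelated exocyclic imide carbonyl is reduced to the primary alcohol while the hindered tert-butyl ester and the stereocentre are untouched at 0 °C.

**Step 7**
Reactants: 11 tert-butyl (3S)-3-[3-(benzyloxy)-4,5-dimethoxybenzyl]-4-hydroxybutanoate
Product: 12 (4S)-4-[3-(benzyloxy)-4,5-dimethoxybenzyl]oxolan-2-one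
Conditions: p-TsOH·H2O (10 mol %), toluene, 80 °C
Reagents that add atoms: none
Why: Acid-catalysed lactonisation (intramolecular transesterification) to the five-membered lactone, which does not touch the stereocentre and avoids the free tert-butyl cation that TFA would release onto the electron-rich arene.

**Step 8**
Reactants: 12 (4S)-4-[3-(benzyloxy)-4,5-dimethoxybenzyl]oxolan-2-one; 13 3,4,5-trimethoxybenzaldehyde
Product: 15 (3R,4S)-4-[3-(benzyloxy)-4,5-dimethoxybenzyl]-3-[hydroxy(3,4,5-trimethoxyphenyl)methyl]oxolan-2-one (both carbinol epimers), via lithium enolate 14 (not isolated)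
Conditions: LiHMDS (1.1 equiv), THF, −78 °C; then 13 (1.2 equiv), −78 °C; AcOH quench at −78 °C
Reagents that add atoms: lithium bis(trimethylsilyl)amide, C[Si](C)(C)[N-][Si](C)(C)C.[Li+] (only its lithium, and only in 14)
Why: Intermolecular aldol addition, in which the lactone enolate adds to the aldehyde on the face opposite the C-4 arylmethyl group so the new C-3 centre is trans to it (3R, typically >95:5), while the carbinol carbon forms as an epimer mixture that step 10 makes irrelevant.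

**Step 9**
Reactants: 15 (3R,4S)-4-[3-(benzyloxy)-4,5-dimethoxybenzyl]-3-[hydroxy(3,4,5-trimethoxyphenyl)methyl]oxolan-2-one
Product: 16 (2S,3S)-2-[3-(benzyloxy)-4,5-dimethoxybenzyl]-3-[hydroxy(3,4,5-trimethoxyphenyl)methyl]butane-1,4-diol (both carbinol epimers)
Conditions: LiAlH4 (3 equiv), THF, 0 °C → rt; Fieser work-up
Reagents that add atoms: none
Why: Hydride reduction of the lactone to the 1,4-diol, fast enough at 0 °C to outrun retro-aldol cleavage and touching neither stereocentre nor the benzyl ether.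

**Step 10**
Reactants: 16 (2S,3S)-2-[3-(benzyloxy)-4,5-dimethoxybenzyl]-3-[hydroxy(3,4,5-trimethoxyphenyl)methyl]butane-1,4-diol
Product: 17 [(2R,3S,4S)-4-[3-(benzyloxy)-4,5-dimethoxybenzyl]-2-(3,4,5-trimethoxyphenyl)oxolan-3-yl]methanol
Conditions: (+)-CSA (0.2 equiv), CH2Cl2, 0 °C → rt; Et3N quench as soon as 16 is consumed
Reagents that add atoms: none
Why: SN1 dehydrative cycloetherification, in which both carbinol epimers ionise to the same alkoxy-stabilised benzylic cation, the C-1 hydroxyl closes the five-membered ring (the other primary hydroxyl could only give an oxetane), and closure/equilibration places the aryl group trans to the adjacent CH2OH, setting C-2 as R, with water the only by-product.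

**Step 11**
Reactants: 17 [(2R,3S,4S)-4-[3-(benzyloxy)-4,5-dimethoxybenzyl]-2-(3,4,5-trimethoxyphenyl)oxolan-3-yl]methanol
Product: 18 5-{[(3S,4S,5R)-4-(hydroxymethyl)-5-(3,4,5-trimethoxyphenyl)oxolan-3-yl]methyl}-2,3-dimethoxyphenol (CNP0121704.1)
Conditions: H2 (1 atm), 10% Pd/C, EtOAc, rt; stopped on consumption of 17
Reagents that add atoms: none
Why: Catalytic hydrogenolysis of the aryl benzyl ether, which under neutral conditions in EtOAc is much faster than cleavage of the non-phenolic benzylic C–O bond of the oxolane, so no stereocentre is affected.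

## Compound list

1 | 3-hydroxy-4,5-dimethoxybenzaldehyde | O=Cc1cc(O)c(OC)c(OC)c1 | starting material
2 | 3-(benzyloxy)-4,5-dimethoxybenzaldehyde | O=Cc1cc(OCc2ccccc2)c(OC)c(OC)c1 | intermediate
3 | [3-(benzyloxy)-4,5-dimethoxyphenyl]methanol | OCc1cc(OCc2ccccc2)c(OC)c(OC)c1 | intermediate
4 | 1-(benzyloxy)-5-(bromomethyl)-2,3-dimethoxybenzene | BrCc1cc(OCc2ccccc2)c(OC)c(OC)c1 | intermediate
5 | (4S)-4-benzyl-1,3-oxazolidin-2-one | O=C1N[C@@H](Cc2ccccc2)CO1 | starting material
6 | 4-tert-butoxy-4-oxobutanoic acid | OC(=O)CCC(=O)OC(C)(C)C | starting material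
7 | 4-tert-butoxy-4-oxobutanoic pivalic anhydride (not isolated) | CC(C)(C)C(=O)OC(=O)CCC(=O)OC(C)(C)C | intermediate
8 | tert-butyl 4-[(4S)-4-benzyl-2-oxo-1,3-oxazolidin-3-yl]-4-oxobutanoate | O=C1OC[C@H](Cc2ccccc2)N1C(=O)CCC(=O)OC(C)(C)C | intermediate
9 | sodium (Z)-enolate of 8 (not isolated) | [Na+].[O-]/C(=C\CC(=O)OC(C)(C)C)N1[C@@H](Cc2ccccc2)COC1=O | intermediate
10 | tert-butyl (3S)-3-[3-(benzyloxy)-4,5-dimethoxybenzyl]-4-[(4S)-4-benzyl-2-oxo-1,3-oxazolidin-3-yl]-4-oxobutanoate | O=C1OC[C@H](Cc2ccccc2)N1C(=O)[C@@H](Cc3cc(OC)c(OC)c(OCc4ccccc4)c3)CC(=O)OC(C)(C)C | intermediate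
11 | tert-butyl (3S)-3-[3-(benzyloxy)-4,5-dimethoxybenzyl]-4-hydroxybutanoate | OC[C@@H](Cc1cc(OC)c(OC)c(OCc2ccccc2)c1)CC(=O)OC(C)(C)C | intermediate
12 | (4S)-4-[3-(benzyloxy)-4,5-dimethoxybenzyl]oxolan-2-one | O=C1C[C@H](Cc2cc(OC)c(OC)c(OCc3ccccc3)c2)CO1 | intermediate
13 | 3,4,5-trimethoxybenzaldehyde | O=Cc1cc(OC)c(OC)c(OC)c1 | starting material
14 | lithium enolate of 12 (not isolated) | [Li+].[O-]C1=C[C@H](Cc2cc(OC)c(OC)c(OCc3ccccc3)c2)CO1 | intermediate
15 | (3R,4S)-4-[3-(benzyloxy)-4,5-dimethoxybenzyl]-3-[hydroxy(3,4,5-trimethoxyphenyl)methyl]oxolan-2-one, carbinol epimers | O=C1OC[C@@H](Cc2cc(OC)c(OC)c(OCc3ccccc3)c2)[C@@H]1C(O)c4cc(OC)c(OC)c(OC)c4 | intermediate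
16 | (2S,3S)-2-[3-(benzyloxy)-4,5-dimethoxybenzyl]-3-[hydroxy(3,4,5-trimethoxyphenyl)methyl]butane-1,4-diol, carbinol epimers | OC[C@@H](Cc1cc(OC)c(OC)c(OCc2ccccc2)c1)[C@@H](CO)C(O)c3cc(OC)c(OC)c(OC)c3 | intermediate
17 | [(2R,3S,4S)-4-[3-(benzyloxy)-4,5-dimethoxybenzyl]-2-(3,4,5-trimethoxyphenyl)oxolan-3-yl]methanol | COc1cc(C[C@@H]2CO[C@@H](c3cc(OC)c(OC)c(OC)c3)[C@@H]2CO)cc(OCc4ccccc4)c1OC | intermediate
18 | 5-{[(3S,4S,5R)-4-(hydroxymethyl)-5-(3,4,5-trimethoxyphenyl)oxolan-3-yl]methyl}-2,3-dimethoxyphenol | COc1cc(C[C@@H]2CO[C@@H](c3cc(OC)c(OC)c(OC)c3)[C@@H]2CO)cc(O)c1OC | target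

## Totals and risks

Total step count: 11.
Longest linear sequence: 10 steps (1 → 18 through steps 1, 2, 3, 5, 6, 7, 8, 9, 10, 11); step 4 is a one-step side branch.

**Step 5 (auxiliary alkylation).** The electron-rich benzylic bromide 4 is labile and the succinyl imide enolate may alkylate sluggishly. The fallback exchanges the roles of the two partners, so that the aryl group sits in the acyl chain and the ester arm is the electrophile. It sets out from aldehyde 2: Doebner condensation with malonic acid (pyridine, cat. piperidine, 90 °C) gives (E)-3-[3-(benzyloxy)-4,5-dimethoxyphenyl]prop-2-enoic acid F1. Nickel boride reduction (NaBH4, NiCl2·6H2O, MeOH, 0 °C) saturates the alkene without touching the benzyl ether and gives 3-[3-(benzyloxy)-4,5-dimethoxyphenyl]propanoic acid F2. Coupling with commercial (4R)-4-benzyl-1,3-oxazolidin-2-one (PivCl, Et3N, LiCl, THF) gives (4R)-4-benzyl-3-{3-[3-(benzyloxy)-4,5-dimethoxyphenyl]propanoyl}-1,3-oxazolidin-2-one F3. Its sodium enolate (NaHMDS, THF, −78 °C) is alkylated with tert-butyl bromoacetate to give tert-butyl (3S)-3-[3-(benzyloxy)-4,5-dimethoxybenzyl]-4-[(4R)-4-benzyl-2-oxo-1,3-oxazolidin-3-yl]-4-oxobutanoate F4. The enantiomeric auxiliary is needed because the group that was the electrophile now sits on the enolate. LiBH4 cleavage as in step 6 comes back to the route at 11.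

**Step 8 (aldol).** The addition is reversible, so retro-aldol on warming or quenching can cost conversion. The fallback replaces it with an irreversible Claisen-type C-acylation followed by ketone reduction. It sets out from lactone 12: its lithium enolate (LiHMDS 2.2 equiv, THF, −78 °C) is acylated with 3,4,5-trimethoxybenzoyl chloride to give (3R,4S)-4-[3-(benzyloxy)-4,5-dimethoxybenzyl]-3-(3,4,5-trimethoxybenzoyl)oxolan-2-one F5. This is held as its enolate until work-up, and trans is its thermodynamic configuration. NaBH4 in MeOH at −20 °C reduces only the ketone and comes back to the route at 15 (both carbinol epimers, which is immaterial).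

**Step 10 (cationic ring closure).** The benzylic cation can also be captured by the electron-rich benzyloxy-dimethoxyphenyl ring (six-membered Friedel–Crafts closure to an aryltetralin), and the product can re-ionise under acid. The fallback closes the ring through a para-quinone methide under near-neutral conditions and installs the last O-methyl group afterwards. It sets out from lactone 12 (through its enolate 14): aldol as in step 8, but with 4-[(tert-butyldimethylsilyl)oxy]-3,5-dimethoxybenzaldehyde F6 (from syringaldehyde, TBSCl, imidazole, DMF), gives (3R,4S)-4-[3-(benzyloxy)-4,5-dimethoxybenzyl]-3-[{4-[(tert-butyldimethylsilyl)oxy]-3,5-dimethoxyphenyl}(hydroxy)methyl]oxolan-2-one F7. LiAlH4 (THF, 0 °C) followed by Bu4NF gives (2S,3S)-2-[3-(benzyloxy)-4,5-dimethoxybenzyl]-3-[hydroxy(4-hydroxy-3,5-dimethoxyphenyl)methyl]butane-1,4-diol F8. With the free para-hydroxyl the carbinol ionises as a neutral quinone methide with PPTS (cat.) in CH2Cl2 at 0 °C, and the C-1 hydroxyl adds reversibly (oxa-Michael). This gives the 2,3-trans ether 4-[(2R,3S,4S)-4-[3-(benzyloxy)-4,5-dimethoxybenzyl]-3-(hydroxymethyl)oxolan-2-yl]-2,6-dimethoxyphenol F9 under conditions too mild for Friedel–Crafts closure. MeI/K2CO3 in acetone methylates the only free phenol and comes back to the route at 17.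

## Further compounds

F1 | step 5 | (E)-3-[3-(benzyloxy)-4,5-dimethoxyphenyl]prop-2-enoic acid | OC(=O)/C=C/c1cc(OC)c(OC)c(OCc2ccccc2)c1
F2 | step 5 | 3-[3-(benzyloxy)-4,5-dimethoxyphenyl]propanoic acid | OC(=O)CCc1cc(OC)c(OC)c(OCc2ccccc2)c1
F3 | step 5 | (4R)-4-benzyl-3-{3-[3-(benzyloxy)-4,5-dimethoxyphenyl]propanoyl}-1,3-oxazolidin-2-one | O=C1OC[C@@H](Cc2ccccc2)N1C(=O)CCc3cc(OC)c(OC)c(OCc4ccccc4)c3
F4 | step 5 | tert-butyl (3S)-3-[3-(benzyloxy)-4,5-dimethoxybenzyl]-4-[(4R)-4-benzyl-2-oxo-1,3-oxazolidin-3-yl]-4-oxobutanoate | O=C1OC[C@@H](Cc2ccccc2)N1C(=O)[C@@H](Cc3cc(OC)c(OC)c(OCc4ccccc4)c3)CC(=O)OC(C)(C)C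
F5 | step 8 | (3R,4S)-4-[3-(benzyloxy)-4,5-dimethoxybenzyl]-3-(3,4,5-trimethoxybenzoyl)oxolan-2-one | O=C1OC[C@@H](Cc2cc(OC)c(OC)c(OCc3ccccc3)c2)[C@@H]1C(=O)c4cc(OC)c(OC)c(OC)c4
F6 | step 10 | 4-[(tert-butyldimethylsilyl)oxy]-3,5-dimethoxybenzaldehyde | O=Cc1cc(OC)c(O[Si](C)(C)C(C)(C)C)c(OC)c1
F7 | step 10 | (3R,4S)-4-[3-(benzyloxy)-4,5-dimethoxybenzyl]-3-[{4-[(tert-butyldimethylsilyl)oxy]-3,5-dimethoxyphenyl}(hydroxy)methyl]oxolan-2-one, carbinol epimers | O=C1OC[C@@H](Cc2cc(OC)c(OC)c(OCc3ccccc3)c2)[C@@H]1C(O)c4cc(OC)c(O[Si](C)(C)C(C)(C)C)c(OC)c4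
F8 | step 10 | (2S,3S)-2-[3-(benzyloxy)-4,5-dimethoxybenzyl]-3-[hydroxy(4-hydroxy-3,5-dimethoxyphenyl)methyl]butane-1,4-diol, carbinol epimers | OC[C@@H](Cc1cc(OC)c(OC)c(OCc2ccccc2)c1)[C@@H](CO)C(O)c3cc(OC)c(O)c(OC)c3
F9 | step 10 | 4-[(2R,3S,4S)-4-[3-(benzyloxy)-4,5-dimethoxybenzyl]-3-(hydroxymethyl)oxolan-2-yl]-2,6-dimethoxyphenol | COc1cc(C[C@@H]2CO[C@@H](c3cc(OC)c(O)c(OC)c3)[C@@H]2CO)cc(OCc4ccccc4)c1OC
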